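Ring C is disconnected at the O1–C8a bond. Because O5 and O8 are para to each other on ring A, ring A can be oxidised to a para-quinone in which C8a is a vinylogous ester carbon activated by both C5=O and the C4 ketone. Anodic oxidation of an acylhydroquinone therefore unmasks this electrophile and, in the same operation, lets the enol oxygen of a side-chain 1,3-diketone displace the C8a methoxy group, closing the pyranone with no choice between O5 and O8a. The precursor is a fully substituted 2,6-dimethoxyhydroquinone carrying the prenyl group and a 2-silyloxy-3-phenylpropane-1,3-dione chain, built by two directed lithiations.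

Key step: step 7

Assumption: the N-methoxy-N-methylamide used in step 4 is taken as a catalogue reagent; if it has to be made, it is one step from commercial ethyl (tert-butyldimethylsilyloxy)acetate (MeNHOMe·HCl, i-PrMgCl).
Remark: flavone numbering is used for ring atoms throughout; the only stereocentre on the route (C2 of the dione precursor) is racemic, enolisable and becomes sp2 in the key step, and the target has none.

Step 1
Reactants: 1 2,6-dimethoxy-1,4-benzoquinone
Product: 2 2,6-dimethoxybenzene-1,4-diol
Conditions: Na2S2O4, THF/H2O, rt, argon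
Reagents that add atoms: none
Why: dithionite reduction of a para-quinone to its hydroquinone is a standard two-electron reduction that touches nothing else; the air-sensitive diol is used at once.

Step 2
Reactants: 2 2,6-dimethoxybenzene-1,4-diol; 3 chloromethyl methyl ether
Product: 4 1,3-dimethoxy-2,5-bis(methoxymethoxy)benzene
Conditions: NaH, MOMCl, DMF, 0 °C → rt, argon
Reagents that add atoms: chloromethyl methyl ether (MOMCl), COCCl
Why: Williamson-type O-alkylation of both phenoxides gives the bis-acetal, chosen because MOM ethers survive alkyllithiums, direct ortho-lithiation and can later be removed without protic acid.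

Step 3
Reactants: 4 1,3-dimethoxy-2,5-bis(methoxymethoxy)benzene; 5 prenyl bromide
Product: 7 1,3-dimethoxy-2,5-bis(methoxymethoxy)-4-(3-methylbut-2-en-1-yl)benzene, via aryllithium 6 (not isolated)
Conditions: n-BuLi (1.1 equiv), THF, 0 °C; then CuI (10 mol %), prenyl bromide, −78 °C → rt
Reagents that add atoms: prenyl bromide (1-bromo-3-methylbut-2-ene), CC(C)=CCBr
Why: directed ortho-metalation at one of the two equivalent ring CH positions (each flanked by OMe and OMOM) followed by copper-catalysed allylic substitution at the primary carbon of prenyl bromide should give the linear prenyl arene, and the first lithiation deactivates the ring towards a second.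

Step 4
Reactants: 7 1,3-dimethoxy-2,5-bis(methoxymethoxy)-4-(3-methylbut-2-en-1-yl)benzene; 8 2-[(tert-butyldimethylsilyl)oxy]-N-methoxy-N-methylacetamide
Product: 10 2-[(tert-butyldimethylsilyl)oxy]-1-[2,4-dimethoxy-3,6-bis(methoxymethoxy)-5-(3-methylbut-2-en-1-yl)phenyl]ethan-1-one, via prenylated aryllithium 9 (not isolated)
Conditions: n-BuLi (1.2 equiv), THF, −20 → 0 °C; then amide 8, −78 → 0 °C; then AcOH
Reagents that add atoms: 2-[(tert-butyldimethylsilyl)oxy]-N-methoxy-N-methylacetamide, CON(C)C(=O)CO[Si](C)(C)C(C)(C)C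
Why: a second directed ortho-metalation at the only remaining ring CH (again between OMe and OMOM) and a Weinreb ketone synthesis should place the silyloxyacetyl group without over-addition, since the N-methoxy-N-methylamide stops at the ketone stage.

Step 5
Reactants: 10 2-[(tert-butyldimethylsilyl)oxy]-1-[2,4-dimethoxy-3,6-bis(methoxymethoxy)-5-(3-methylbut-2-en-1-yl)phenyl]ethan-1-one
Product: 12 2-[(tert-butyldimethylsilyl)oxy]-1-[3,6-dihydroxy-2,4-dimethoxy-5-(3-methylbut-2-en-1-yl)phenyl]ethan-1-one, via bis(trimethylsilyl) ether 11 (not isolated)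
Conditions: TMSOTf, 2,2'-bipyridyl, CH2Cl2, 0 °C → rt; then H2O; degassed aq NaHCO3 work-up
Reagents that add atoms: none
Why: silyl triflate–bipyridyl cleavage of aryl MOM acetals converts each ArOCH2OMe into ArOSiMe3, which water hydrolyses, and because no protic acid is present the alkyl TBS ether should survive and the prenyl group should not cyclise onto the new ortho phenol.

Step 6
Reactants: 12 2-[(tert-butyldimethylsilyl)oxy]-1-[3,6-dihydroxy-2,4-dimethoxy-5-(3-methylbut-2-en-1-yl)phenyl]ethan-1-one; 13 benzoyl chloride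
Product: 14 2-[(tert-butyldimethylsilyl)oxy]-1-[3,6-dihydroxy-2,4-dimethoxy-5-(3-methylbut-2-en-1-yl)phenyl]-3-phenylpropane-1,3-dione (racemic)
Conditions: LiN(SiMe3)2 (4.2 equiv), THF, −78 °C; PhCOCl (1.05 equiv), −78 °C → rt; AcOH quench, argon; product kept from acid and air
Reagents that add atoms: benzoyl chloride, O=C(Cl)c1ccccc1
Why: crossed Claisen-type C-aroylation of the fully deprotonated o-hydroxyaryl ketone should give the 1,3-diketone, any benzoate formed on the ortho phenoxide being carried to carbon by Baker–Venkataraman rearrangement under the same base; the new C2 centre is racemic and needs no control.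

Step 7
Reactants: 14 2-[(tert-butyldimethylsilyl)oxy]-1-[3,6-dihydroxy-2,4-dimethoxy-5-(3-methylbut-2-en-1-yl)phenyl]-3-phenylpropane-1,3-dione (racemic)
Product: 16 3-[(tert-butyldimethylsilyl)oxy]-7-methoxy-6-(3-methylbut-2-en-1-yl)-2-phenyl-4H-chromene-4,5,8-trione, via acylquinone 15 (not isolated)
Conditions: divided cell, graphite anode, Pt cathode, LiClO4 (0.1 M), 2,6-lutidine (2.2 equiv), MeOH/MeCN, controlled potential just above the hydroquinone wave (about +0.5 V vs Ag/AgCl, to be set by voltammetry), 2 F/mol, 0 °C → rt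
Reagents that add atoms: none
Why: Proposed new method: the hydroquinone of 14 gives up two electrons and two protons at the anode to form acylquinone 15, in which C8a is a vinylogous ester carbon β to both C5=O and the C4 ketone; the enol oxygen on the benzoyl carbon adds to C8a and methanol is expelled (addition–elimination), which makes the O1–C8a bond. The closest known reactions are the anodic generation of quinones that are trapped in the cell by 1,3-dicarbonyl compounds (benzofuran electrosynthesis) and the exchange of quinone alkoxy groups by oxygen nucleophiles through addition–elimination; closure of a flavone by an enol oxygen in this way has not been shown. Ring C closes in a 6-endo-trig mode on the C4a=C8a double bond, and no stereocentre is formed because C3 becomes sp2. Chemoselectivity is set by the potential, since the electron-rich hydroquinone should be oxidised far below the prenyl alkene, and lutidine is too weak a base to tautomerise the prenylquinone to a quinone methide. Site selectivity is set by the substrate: O5 is a carbonyl in 15 and cannot act as a nucleophile, the C7 methoxy group is out of reach of the enol, and attack through carbon would need a four-membered ring.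

Step 8
Reactants: 16 3-[(tert-butyldimethylsilyl)oxy]-7-methoxy-6-(3-methylbut-2-en-1-yl)-2-phenyl-4H-chromene-4,5,8-trione
Product: 17 3-[(tert-butyldimethylsilyl)oxy]-7-hydroxy-6-(3-methylbut-2-en-1-yl)-2-phenyl-4H-chromene-4,5,8-trione
Conditions: LiCl, DMF, 80 °C; cold dilute HCl work-up
Reagents that add atoms: none
Why: SN2 O-demethylation by chloride at the methyl of the C7 vinylogous ester should be easy because the leaving group is the stabilised anion of a 2-hydroxy-1,4-quinone, and chloride attacks only the sp3 carbon, so pyranone, quinone and prenyl group are spared (partial silyl loss would be harmless).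

Step 9
Reactants: 17 3-[(tert-butyldimethylsilyl)oxy]-7-hydroxy-6-(3-methylbut-2-en-1-yl)-2-phenyl-4H-chromene-4,5,8-trione
Product: 19 platanetin (3,5,7,8-tetrahydroxy-6-(3-methylbut-2-en-1-yl)-2-phenyl-4H-chromen-4-one), via dihydroxyquinone 18 (not isolated)
Conditions: Et3N·3HF, THF, 0 °C → rt; then aq Na2S2O4, EtOAc, rt, argon
Reagents that add atoms: none
Why: fluoride desilylation of the C3 silyl ether under non-basic conditions followed in the same flask by dithionite reduction of the 5,8-quinone should give the tetrol, and finishing under reducing conditions protects the air-sensitive 5,7,8-trihydroxy ring A.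

Compound list
1 | 2,6-dimethoxy-1,4-benzoquinone | COC1=CC(=O)C=C(OC)C1=O | starting material
2 | 2,6-dimethoxybenzene-1,4-diol | COc1cc(O)cc(OC)c1O | intermediate
3 | chloromethyl methyl ether (MOMCl) | COCCl | starting material
4 | 1,3-dimethoxy-2,5-bis(methoxymethoxy)benzene | COCOc1cc(OC)c(OCOC)c(OC)c1 | intermediate
5 | prenyl bromide (1-bromo-3-methylbut-2-ene) | CC(C)=CCBr | starting material
6 | 2,4-dimethoxy-3,6-bis(methoxymethoxy)phenyllithium | [Li]c1c(OC)c(OCOC)c(OC)cc1OCOC | intermediate
7 | 1,3-dimethoxy-2,5-bis(methoxymethoxy)-4-(3-methylbut-2-en-1-yl)benzene | CC(C)=CCc1c(OC)c(OCOC)c(OC)cc1OCOC | intermediate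
8 | 2-[(tert-butyldimethylsilyl)oxy]-N-methoxy-N-methylacetamide | CON(C)C(=O)CO[Si](C)(C)C(C)(C)C | starting material
9 | 2,4-dimethoxy-3,6-bis(methoxymethoxy)-5-(3-methylbut-2-en-1-yl)phenyllithium | [Li]c1c(OC)c(OCOC)c(OC)c(CC=C(C)C)c1OCOC | intermediate
10 | 2-[(tert-butyldimethylsilyl)oxy]-1-[2,4-dimethoxy-3,6-bis(methoxymethoxy)-5-(3-methylbut-2-en-1-yl)phenyl]ethan-1-one | CC(C)=CCc1c(OC)c(OCOC)c(OC)c(C(=O)CO[Si](C)(C)C(C)(C)C)c1OCOC | intermediate
11 | 2-[(tert-butyldimethylsilyl)oxy]-1-[2,4-dimethoxy-5-(3-methylbut-2-en-1-yl)-3,6-bis(trimethylsilyloxy)phenyl]ethan-1-one | CC(C)=CCc1c(OC)c(O[Si](C)(C)C)c(OC)c(C(=O)CO[Si](C)(C)C(C)(C)C)c1O[Si](C)(C)C | intermediate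
12 | 2-[(tert-butyldimethylsilyl)oxy]-1-[3,6-dihydroxy-2,4-dimethoxy-5-(3-methylbut-2-en-1-yl)phenyl]ethan-1-one | CC(C)=CCc1c(OC)c(O)c(OC)c(C(=O)CO[Si](C)(C)C(C)(C)C)c1O | intermediate
13 | benzoyl chloride | O=C(Cl)c1ccccc1 | starting material
14 | 2-[(tert-butyldimethylsilyl)oxy]-1-[3,6-dihydroxy-2,4-dimethoxy-5-(3-methylbut-2-en-1-yl)phenyl]-3-phenylpropane-1,3-dione (racemic at C2, enolisable) | CC(C)=CCc1c(OC)c(O)c(OC)c(C(=O)C(O[Si](C)(C)C(C)(C)C)C(=O)c2ccccc2)c1O | intermediate
15 | 2-{2-[(tert-butyldimethylsilyl)oxy]-3-oxo-3-phenylpropanoyl}-3,5-dimethoxy-6-(3-methylbut-2-en-1-yl)-1,4-benzoquinone (racemic, enolisable) | CC(C)=CCC1=C(OC)C(=O)C(OC)=C(C(=O)C(O[Si](C)(C)C(C)(C)C)C(=O)c2ccccc2)C1=O | intermediate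
16 | 3-[(tert-butyldimethylsilyl)oxy]-7-methoxy-6-(3-methylbut-2-en-1-yl)-2-phenyl-4H-chromene-4,5,8-trione | CC(C)=CCC1=C(OC)C(=O)C2=C(C1=O)C(=O)C(O[Si](C)(C)C(C)(C)C)=C(c1ccccc1)O2 | intermediate
17 | 3-[(tert-butyldimethylsilyl)oxy]-7-hydroxy-6-(3-methylbut-2-en-1-yl)-2-phenyl-4H-chromene-4,5,8-trione | CC(C)=CCC1=C(O)C(=O)C2=C(C1=O)C(=O)C(O[Si](C)(C)C(C)(C)C)=C(c1ccccc1)O2 | intermediate
18 | 3,7-dihydroxy-6-(3-methylbut-2-en-1-yl)-2-phenyl-4H-chromene-4,5,8-trione | CC(C)=CCC1=C(O)C(=O)C2=C(C1=O)C(=O)C(O)=C(c1ccccc1)O2 | intermediate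
19 | platanetin, 3,5,7,8-tetrahydroxy-6-(3-methylbut-2-en-1-yl)-2-phenyl-4H-chromen-4-one (no stereocentre) | CC(C)=CCc1c(O)c(O)c2oc(-c3ccccc3)c(O)c(=O)c2c1O | target

Total step count: 9. Longest linear sequence: 9 steps (1 → 19); compounds 3, 5, 8 and 13 are bought.

Steps most likely to fail

Step 7 (the new method). After oxidation the enol oxygen may be too slow to displace methoxide, so that the acylquinone is consumed by addition of methanol or of a second substrate molecule, or by base-induced tautomerisation towards a quinone methide at the prenyl CH2. The fallback uses only established reaction types and closes ring C at O1–C2 instead. It sets out from 14, which is oxidised chemically with Ag2O in Et2O over MgSO4 to give isolated 15. LiCl (about 1 equiv) in DMF at room temperature should then demethylate only the doubly activated C8a vinylogous ester, giving 2-{2-[(tert-butyldimethylsilyl)oxy]-3-oxo-3-phenylpropanoyl}-3-hydroxy-5-methoxy-6-(3-methylbut-2-en-1-yl)-1,4-benzoquinone F1. This o-hydroxyaryl-type 1,3-diketone is cyclodehydrated in the classical flavone manner (PPTS, toluene, 4 Å sieves, 60 °C), the C8a oxygen now attacking the benzoyl carbon, and the route is rejoined at 16. Because C5 stays a carbonyl and C7 keeps its methyl ether, only one hydroxyl can close.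

Step 4. The second metalation may deprotonate the benzylic–allylic CH2 of the prenyl group instead of the ring, and the hindered aryllithium may enolise or fragment the amide instead of adding to it. The fallback replaces C–H deprotonation by halogen–metal exchange and acyl substitution by carbonyl addition–oxidation. It sets out from 4, which is brominated twice (NBS, MeCN, 0 °C) to 1,5-dibromo-2,4-dimethoxy-3,6-bis(methoxymethoxy)benzene F2. One bromine–lithium exchange (n-BuLi, 1 equiv, THF, −78 °C) gives 5-bromo-2,4-dimethoxy-3,6-bis(methoxymethoxy)phenyllithium F3, which is prenylated (CuI, prenyl bromide) to 1-bromo-2,4-dimethoxy-3,6-bis(methoxymethoxy)-5-(3-methylbut-2-en-1-yl)benzene F4. A second exchange at −78 °C, faster than any deprotonation, gives aryllithium 9, which is added to commercial (tert-butyldimethylsilyloxy)acetaldehyde to give 2-[(tert-butyldimethylsilyl)oxy]-1-[2,4-dimethoxy-3,6-bis(methoxymethoxy)-5-(3-methylbut-2-en-1-yl)phenyl]ethan-1-ol F5 (racemic). Oxidation with DMP and NaHCO3 in CH2Cl2 rejoins the route at 10.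

Step 6. The acid chloride may acylate the hindered, non-chelated phenoxide or react twice, and the hydroquinone polyanion may be oxidised by traces of air. The fallback builds the dione by aldol addition and oxidation while the hydroquinone is still protected. It sets out from 10, whose lithium enolate (LiN(SiMe3)2, THF, −78 °C) is added to benzaldehyde to give 2-[(tert-butyldimethylsilyl)oxy]-1-[2,4-dimethoxy-3,6-bis(methoxymethoxy)-5-(3-methylbut-2-en-1-yl)phenyl]-3-hydroxy-3-phenylpropan-1-one F6 (diastereomer mixture, both centres lost later). DMP oxidation gives 2-[(tert-butyldimethylsilyl)oxy]-1-[2,4-dimethoxy-3,6-bis(methoxymethoxy)-5-(3-methylbut-2-en-1-yl)phenyl]-3-phenylpropane-1,3-dione F7 (racemic). The acetals are then removed as in step 5 (TMSOTf, 2,2'-bipyridyl, then water) through 2-[(tert-butyldimethylsilyl)oxy]-1-[2,4-dimethoxy-5-(3-methylbut-2-en-1-yl)-3,6-bis(trimethylsilyloxy)phenyl]-3-phenylpropane-1,3-dione F8 (not isolated), and the route is rejoined at 14.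

Further compounds
F1 | step 7 | 2-{2-[(tert-butyldimethylsilyl)oxy]-3-oxo-3-phenylpropanoyl}-3-hydroxy-5-methoxy-6-(3-methylbut-2-en-1-yl)-1,4-benzoquinone (racemic, enolisable) | CC(C)=CCC1=C(OC)C(=O)C(O)=C(C(=O)C(O[Si](C)(C)C(C)(C)C)C(=O)c2ccccc2)C1=O
F2 | step 4 | 1,5-dibromo-2,4-dimethoxy-3,6-bis(methoxymethoxy)benzene | COCOc1c(Br)c(OC)c(OCOC)c(OC)c1Br
F3 | step 4 | 5-bromo-2,4-dimethoxy-3,6-bis(methoxymethoxy)phenyllithium | [Li]c1c(OC)c(OCOC)c(OC)c(Br)c1OCOC
F4 | step 4 | 1-bromo-2,4-dimethoxy-3,6-bis(methoxymethoxy)-5-(3-methylbut-2-en-1-yl)benzene | CC(C)=CCc1c(OC)c(OCOC)c(OC)c(Br)c1OCOC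
F5 | step 4 | 2-[(tert-butyldimethylsilyl)oxy]-1-[2,4-dimethoxy-3,6-bis(methoxymethoxy)-5-(3-methylbut-2-en-1-yl)phenyl]ethan-1-ol (racemic) | CC(C)=CCc1c(OC)c(OCOC)c(OC)c(C(O)CO[Si](C)(C)C(C)(C)C)c1OCOC
F6 | step 6 | 2-[(tert-butyldimethylsilyl)oxy]-1-[2,4-dimethoxy-3,6-bis(methoxymethoxy)-5-(3-methylbut-2-en-1-yl)phenyl]-3-hydroxy-3-phenylpropan-1-one (diastereomer mixture, racemic) | CC(C)=CCc1c(OC)c(OCOC)c(OC)c(C(=O)C(O[Si](C)(C)C(C)(C)C)C(O)c2ccccc2)c1OCOC
F7 | step 6 | 2-[(tert-butyldimethylsilyl)oxy]-1-[2,4-dimethoxy-3,6-bis(methoxymethoxy)-5-(3-methylbut-2-en-1-yl)phenyl]-3-phenylpropane-1,3-dione (racemic) | CC(C)=CCc1c(OC)c(OCOC)c(OC)c(C(=O)C(O[Si](C)(C)C(C)(C)C)C(=O)c2ccccc2)c1OCOC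
F8 | step 6 | 2-[(tert-butyldimethylsilyl)oxy]-1-[2,4-dimethoxy-5-(3-methylbut-2-en-1-yl)-3,6-bis(trimethylsilyloxy)phenyl]-3-phenylpropane-1,3-dione (racemic) | CC(C)=CCc1c(OC)c(O[Si](C)(C)C)c(OC)c(C(=O)C(O[Si](C)(C)C(C)(C)C)C(=O)c2ccccc2)c1O[Si](C)(C)C
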